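**Plan**

- Retrosynthesis: after removal of the two silyl groups, both C11–C12 (C11′–C12′) single bonds and both C13–CH3 (C13′–CH3) bonds are cut in one operation. This gives a C8 diene-diyne (C12 to C12′ through C15–C15′), two methyl groups and two copies of a C15 retro-trienyl iodide (C1–C11).
- Enabling feature: each half carries an (E)-trisubstituted C12=C13 alkene with its methyl on C13, joined by the C11–C12 single bond to the ring-bearing triene and flanking the central C14=C15–C15′=C14′ diene; the halves are related by C2 symmetry.
- The iodide is cut at C10=C11 (Takai), C8=C9 (Wittig) and C6=C7 (Peterson) back to ketoisophorone, which supplies the trimethylcyclohexene ring intact. The diyne is cut at both alkynes back to a muconate-derived dial.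
- Forward: the chain grows from ring carbon C6 to C7, C9 and C11; the diyne is then methylaluminated at both ends and joined to two iodides. No ring is formed anywhere in the route.
- Stereochemistry: C3 and C3′ (S) come from asymmetric transfer hydrogenation of the C4 carbonyl of ketoisophorone. Alkene geometry comes from the stabilised ylide, the Takai reaction, syn-methylalumination and retentive coupling; 6E is secured by separation and recycling after the Peterson step.

Key step: step 12

Remark: dimethyl (2E,4E)-muconate and ketoisophorone are taken as commercial. Ketoisophorone is chosen as the ring source because a base-mediated aldol condensation of isophorone itself would be expected to engage its C3 methyl group and not the ring CH2.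
Remark: the (S,S)-configured ruthenium catalyst is assumed to give the (S)-carbinol, by analogy with aryl ketones, the C2=C3 bond taking the place of the aryl group. Compounds 11 to 18 are to be handled under argon, in dim light and away from acid.

**Route**

Step 1
Reactants: 1 dimethyl (2E,4E)-hexa-2,4-dienedioate
Product: 2 (2E,4E)-hexa-2,4-diene-1,6-diol
Conditions: i-Bu2AlH (4.4 equiv), CH2Cl2, −78 → 0 °C; aqueous KNaC4H4O6 (potassium sodium tartrate)
Reagents that add atoms: none
Why: Aluminium hydride reduction of an α,β-unsaturated ester: i-Bu2AlH delivers hydride 1,2 to both ester carbonyls at low temperature and leaves the E,E-diene untouched, so the allylic diol should form without conjugate reduction.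

Step 2
Reactants: 2 (2E,4E)-hexa-2,4-diene-1,6-diol
Product: 3 (2E,4E)-hexa-2,4-dienedial
Conditions: activated MnO2 (excess), acetone/CH2Cl2, 23 °C
Reagents that add atoms: none
Why: Allylic alcohol oxidation with activated MnO2, which is selective for allylic carbinols, stops at the aldehyde and should keep the E,E geometry of the diene.

Step 3
Reactants: 3 (2E,4E)-hexa-2,4-dienedial
Product: 4 (3E,5E)-1,1,8,8-tetrabromoocta-1,3,5,7-tetraene
Conditions: CBr4 (4.2 equiv), PPh3 (8.4 equiv), CH2Cl2, 0 °C
Reagents that add atoms: carbon tetrabromide, BrC(Br)(Br)Br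
Why: First stage of the Corey–Fuchs alkyne synthesis: the ylide Ph3P=CBr2 formed from PPh3 and CBr4 undergoes a Wittig reaction with each unhindered conjugated aldehyde to give the two 1,1-dibromoalkene ends.

Step 4
Reactants: 4 (3E,5E)-1,1,8,8-tetrabromoocta-1,3,5,7-tetraene
Product: 6 (3E,5E)-1,8-bis(trimethylsilyl)octa-3,5-diene-1,7-diyne, via dilithium diacetylide 5 (not isolated)
Conditions: n-BuLi (4.4 equiv), THF, −78 °C; then Me3SiCl (5 equiv), −78 → 23 °C
Reagents that add atoms: chlorotrimethylsilane, C[Si](C)(C)Cl; n-butyllithium, [Li]CCCC (lithium of intermediate 5)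
Why: Second stage of the Corey–Fuchs sequence: bromine–lithium exchange and Fritsch–Buttenberg–Wiechell rearrangement turn each dibromoalkene into a lithium acetylide, and C-silylation gives a crystalline, storable form of the otherwise polymerisation-prone diyne.

Step 5
Reactants: 6 (3E,5E)-1,8-bis(trimethylsilyl)octa-3,5-diene-1,7-diyne
Product: 7 (3E,5E)-octa-3,5-diene-1,7-diyne
Conditions: K2CO3 (0.2 equiv), MeOH/THF, 0 → 23 °C; pentane/water partition, drying, solvent exchange to ClCH2CH2Cl at 0 °C; solution assayed and used at once
Reagents that add atoms: none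
Why: Base-catalysed methanolysis of the alkynyl C–Si bonds (protodesilylation) should release the two terminal alkynes without touching the E,E-diene, and handling in solution avoids polymerisation of the neat diyne.

Step 6
Reactants: 8 ketoisophorone (2,6,6-trimethylcyclohex-2-ene-1,4-dione)
Product: 9 (4S)-4-hydroxy-2,6,6-trimethylcyclohex-2-en-1-one
Conditions: RuCl(p-cymene)[(S,S)-TsDPEN] (1 mol %), KOH (2 mol %), i-PrOH, 23 °C
Reagents that add atoms: none
Why: Noyori-type asymmetric transfer hydrogenation of a ketone: the ruthenium hydride reduces only the C4 carbonyl, since the C1 carbonyl is screened by the C6 gem-dimethyl group and the C2 methyl, and the CH/π contact between the η6-arene and the C2=C3 bond should direct hydride to the Re face, which sets the (S)-carbinol that becomes C3 of the target.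

Step 7
Reactants: 9 (4S)-4-hydroxy-2,6,6-trimethylcyclohex-2-en-1-one
Product: 10 (4S)-4-[(tert-butyldimethylsilyl)oxy]-2,6,6-trimethylcyclohex-2-en-1-one
Conditions: t-BuMe2SiCl, imidazole, DMF, 23 °C
Reagents that add atoms: tert-butyldimethylsilyl chloride, CC(C)(C)[Si](C)(C)Cl
Why: Standard imidazole-promoted silylation of a secondary alcohol, which masks the carbinol as a base-, hydride- and organometal-stable ether without touching the stereocentre.

Step 8
Reactants: 10 (4S)-4-[(tert-butyldimethylsilyl)oxy]-2,6,6-trimethylcyclohex-2-en-1-one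
Product: 11 (2E)-2-[(4S)-4-[(tert-butyldimethylsilyl)oxy]-2,6,6-trimethylcyclohex-2-en-1-ylidene]acetonitrile
Conditions: Me3SiCH2CN, LiN(i-Pr)2, THF, −78 °C; then 10, −78 → 0 °C; water; chromatographic separation of the E isomer; Z isomer re-equilibrated (cat. I2, hexane, daylight) and recycled
Reagents that add atoms: (trimethylsilyl)acetonitrile, C[Si](C)(C)CC#N
Why: Peterson olefination: the small, linear α-silyl nitrile anion adds 1,2 to the hindered enone carbonyl, where phosphorus ylides would fail, and the lithium β-silyl alkoxide collapses at once with loss of Me3SiOLi to the exocyclic C6=C7 alkene, whose geometry the reaction does not control and which is therefore settled by separation and recycling of the Z isomer.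

Step 9
Reactants: 11 (2E)-2-[(4S)-4-[(tert-butyldimethylsilyl)oxy]-2,6,6-trimethylcyclohex-2-en-1-ylidene]acetonitrile
Product: 13 (2E)-2-[(4S)-4-[(tert-butyldimethylsilyl)oxy]-2,6,6-trimethylcyclohex-2-en-1-ylidene]acetaldehyde, via N-alanyl aldimine 12 (not isolated)
Conditions: i-Bu2AlH (1.2 equiv), toluene, −78 °C; then aqueous KNaC4H4O6, 0 °C
Reagents that add atoms: water, O (aldehyde oxygen); diisobutylaluminium hydride, CC(C)C[AlH]CC(C)C (aluminium of intermediate 12)
Why: Partial reduction of a nitrile with i-Bu2AlH: one hydride adds to give an N-aluminio aldimine that resists further reduction at low temperature and is hydrolysed on mild, non-acidic work-up to the aldehyde with the C6=C7 geometry and the silyl ether intact.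

Step 10
Reactants: 13 (2E)-2-[(4S)-4-[(tert-butyldimethylsilyl)oxy]-2,6,6-trimethylcyclohex-2-en-1-ylidene]acetaldehyde
Product: 14 (2E,4E)-4-[(4S)-4-[(tert-butyldimethylsilyl)oxy]-2,6,6-trimethylcyclohex-2-en-1-ylidene]-2-methylbut-2-enal
Conditions: Ph3P=C(CH3)CHO (1.5 equiv), toluene, 90 °C, dark
Reagents that add atoms: 2-(triphenylphosphoranylidene)propanal, CC(C=O)=P(c1ccccc1)(c1ccccc1)c1ccccc1
Why: Wittig olefination with the stabilised formyl ylide, which reacts under thermodynamic control of the oxaphosphetane to give the (E)-2-methyl enal (C8=C9) and should stop after one homologation because the α-methyl trienal formed is less electrophilic than the dienal.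

Step 11
Reactants: 14 (2E,4E)-4-[(4S)-4-[(tert-butyldimethylsilyl)oxy]-2,6,6-trimethylcyclohex-2-en-1-ylidene]-2-methylbut-2-enal
Product: 15 tert-butyl{[(1S,4E)-4-[(2E,4E)-5-iodo-3-methylpenta-2,4-dien-1-ylidene]-3,5,5-trimethylcyclohex-2-en-1-yl]oxy}dimethylsilane
Conditions: CrCl2 (8 equiv), CHI3 (3 equiv), THF/1,4-dioxane, 0 → 23 °C, dark
Reagents that add atoms: iodoform, IC(I)I
Why: Takai olefination: the geminal dichromium species made from CHI3 and CrCl2 adds to the aldehyde and the β-oxido chromium intermediate eliminates anti-periplanar, which should give the (E)-C10=C11 alkenyl iodide under non-acidic, non-basic conditions that spare the silyl ether.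

Step 12
Reactants: 7 (3E,5E)-octa-3,5-diene-1,7-diyne; 15 tert-butyl{[(1S,4E)-4-[(2E,4E)-5-iodo-3-methylpenta-2,4-dien-1-ylidene]-3,5,5-trimethylcyclohex-2-en-1-yl]oxy}dimethylsilane (2.1 equiv)
Product: 17 (3S,3′S)-eschscholtzxanthin bis(tert-butyldimethylsilyl) ether, via bis(dimethylalanyl)tetraene 16 (not isolated)
Conditions: Me3Al (5 equiv), Cp2ZrCl2 (0.5 equiv), ClCH2CH2Cl, 23 °C; volatiles removed in vacuo; then THF, 15, ZnCl2 (0.6 equiv), Pd2(dba)3 (2.5 mol %), P(2-furyl)3 (10 mol %), 23 °C, dark
Reagents that add atoms: trimethylaluminium, C[Al](C)C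
Why: Cp2ZrCl2 and Me3Al form a chloride-bridged methylzirconium–aluminium species that adds CH3–metal syn across each terminal alkyne of 7 through a four-centre transition state, placing the methyl on the internal carbon (C13, C13′) and the metal on the terminal carbon (C12, C12′), after which zirconium-to-aluminium exchange gives the bis(dimethylalanyl)tetraene 16 with both new alkenes E by construction. After removal of excess Me3Al, zerovalent palladium inserts into the C11–I bond of 15, ZnCl2 shuttles each alkenyl group from aluminium through zinc to palladium, and reductive elimination forms C11–C12 and C11′–C12′ with retention at both sp2 carbons. The closest known reaction type is the zirconium-catalysed methylalumination of terminal, polyene-conjugated alkynes followed by palladium- and zinc-catalysed alkenyl–alkenyl Negishi coupling, a standard way to build the methyl-branched E-trisubstituted alkenes of polyene chains. No ring is closed and no stereocentre is created; the two C3 silyl ethers and the cyclohexene rings are spectators under these non-acidic conditions. The step needs methyl delivery to C13, syn addition and retentive coupling: the first follows from the steric and electronic bias of a terminal alkyne, the second from the concerted carbometalation, the third from stereospecific transmetalation and reductive elimination, while the C14=C15–C15′=C14′ diene is left alone because the catalyst system carbometalates alkynes only. The C2 symmetry of 7 makes both ends equivalent, so one set of conditions should form four skeletal bonds.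

Step 13
Reactants: 17 (3S,3′S)-eschscholtzxanthin bis(tert-butyldimethylsilyl) ether
Product: 18 (3S,3′S)-eschscholtzxanthin, all-E
Conditions: Bu4NF (3 equiv), AcOH (1.5 equiv), THF, 0 → 23 °C, dark; crystallisation from CH2Cl2/hexane
Reagents that add atoms: none
Why: Fluoride-mediated cleavage of silyl ethers, driven by the Si–F bond, is buffered so that neither acid (which would ionise the polyene-conjugated allylic carbinols) nor strong base is present, and it does not touch the C3 stereocentres.

**Compound list**

1 | dimethyl (2E,4E)-hexa-2,4-dienedioate | COC(=O)/C=C/C=C/C(=O)OC | starting material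
2 | (2E,4E)-hexa-2,4-diene-1,6-diol | OC/C=C/C=C/CO | intermediate
3 | (2E,4E)-hexa-2,4-dienedial | O=C/C=C/C=C/C=O | intermediate
4 | (3E,5E)-1,1,8,8-tetrabromoocta-1,3,5,7-tetraene | BrC(Br)=C/C=C/C=C/C=C(Br)Br | intermediate
5 | (3E,5E)-1,8-dilithioocta-3,5-diene-1,7-diyne (dilithium diacetylide, not isolated) | [Li]C#C/C=C/C=C/C#C[Li] | intermediate
6 | (3E,5E)-1,8-bis(trimethylsilyl)octa-3,5-diene-1,7-diyne | C[Si](C)(C)C#C/C=C/C=C/C#C[Si](C)(C)C | intermediate
7 | (3E,5E)-octa-3,5-diene-1,7-diyne | C#C/C=C/C=C/C#C | intermediate
8 | ketoisophorone (2,6,6-trimethylcyclohex-2-ene-1,4-dione) | CC1=CC(=O)CC(C)(C)C1=O | starting material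
9 | (4S)-4-hydroxy-2,6,6-trimethylcyclohex-2-en-1-one | CC1=C[C@@H](O)CC(C)(C)C1=O | intermediate
10 | (4S)-4-[(tert-butyldimethylsilyl)oxy]-2,6,6-trimethylcyclohex-2-en-1-one | CC1=C[C@@H](O[Si](C)(C)C(C)(C)C)CC(C)(C)C1=O | intermediate
11 | (2E)-2-[(4S)-4-[(tert-butyldimethylsilyl)oxy]-2,6,6-trimethylcyclohex-2-en-1-ylidene]acetonitrile | CC1=C[C@@H](O[Si](C)(C)C(C)(C)C)CC(C)(C)\C1=C/C#N | intermediate
12 | N-(diisobutylalanyl) aldimine of 13 (not isolated) | CC1=C[C@@H](O[Si](C)(C)C(C)(C)C)CC(C)(C)\C1=C/C=N[Al](CC(C)C)CC(C)C | intermediate
13 | (2E)-2-[(4S)-4-[(tert-butyldimethylsilyl)oxy]-2,6,6-trimethylcyclohex-2-en-1-ylidene]acetaldehyde | CC1=C[C@@H](O[Si](C)(C)C(C)(C)C)CC(C)(C)\C1=C/C=O | intermediate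
14 | (2E,4E)-4-[(4S)-4-[(tert-butyldimethylsilyl)oxy]-2,6,6-trimethylcyclohex-2-en-1-ylidene]-2-methylbut-2-enal | CC1=C[C@@H](O[Si](C)(C)C(C)(C)C)CC(C)(C)\C1=C/C=C(C)/C=O | intermediate
15 | tert-butyl{[(1S,4E)-4-[(2E,4E)-5-iodo-3-methylpenta-2,4-dien-1-ylidene]-3,5,5-trimethylcyclohex-2-en-1-yl]oxy}dimethylsilane (C15 retro-trienyl iodide) | CC1=C[C@@H](O[Si](C)(C)C(C)(C)C)CC(C)(C)\C1=C/C=C(C)/C=C/I | intermediate
16 | (1E,3E,5E,7E)-1,8-bis(dimethylalanyl)-2,7-dimethylocta-1,3,5,7-tetraene (not isolated) | C[Al](C)/C=C(C)/C=C/C=C/C(C)=C/[Al](C)C | intermediate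
17 | (3S,3′S)-eschscholtzxanthin bis(tert-butyldimethylsilyl) ether, all-E | CC1=C[C@@H](O[Si](C)(C)C(C)(C)C)CC(C)(C)\C1=C/C=C(C)/C=C/C=C(C)/C=C/C=C/C(C)=C/C=C/C(C)=C/C=C1/C(C)=C[C@@H](O[Si](C)(C)C(C)(C)C)CC1(C)C | intermediate
18 | (3S,3′S)-eschscholtzxanthin, all-E | CC1=C[C@@H](O)CC(C)(C)\C1=C/C=C(C)/C=C/C=C(C)/C=C/C=C/C(C)=C/C=C/C(C)=C/C=C1/C(C)=C[C@@H](O)CC1(C)C | target

**Step count and risks**

Total: 13 steps. Longest linear sequence: 8 steps (steps 6 to 13, from ketoisophorone); the diyne branch is 5 steps to the point of convergence.

Steps most likely to fail: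

1. Step 12. The two-fold coupling may stall at the mono-coupled stage, alane ends may be lost by protonolysis or methyl transfer, and diyne 7 may oligomerise under the Lewis-acidic carbometalation conditions. Fallback: the carbometalation is kept but the coupling polarity is reversed. Setting out from 7, the methylalumination is run as before and bis-alane 16 is quenched with iodine (THF, −30 °C) to give the storable (1E,3E,5E,7E)-1,8-diiodo-2,7-dimethylocta-1,3,5,7-tetraene F1, which can be purified and checked for geometry. Setting out from 15, iodine–lithium exchange (t-BuLi, Et2O, −78 °C) and quenching with Bu3SnCl give the trienylstannane F2. A two-fold Stille coupling of F1 with F2 (Pd2(dba)3, AsPh3, THF/NMP, 23 °C, dark) forms the same C11–C12 and C11′–C12′ bonds and returns to the route at 17.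

2. Step 8. The olefination may give poor control of the C6=C7 geometry, and 1,2-addition to the hindered enone may be slow enough for γ-deprotonation to compete. Fallback: setting out from 10, (Z)-2-ethoxyvinyllithium (from (Z)-1-bromo-2-ethoxyethene and t-BuLi, THF, −78 °C) is added to the carbonyl to give (4S)-4-[(tert-butyldimethylsilyl)oxy]-1-[(Z)-2-ethoxyethenyl]-2,6,6-trimethylcyclohex-2-en-1-ol F3 as a mixture of carbinol epimers. Brief treatment with dilute aqueous oxalic acid in THF at 0 °C hydrolyses the enol ether and dehydrates the tertiary carbinol; C7 carries the only β-hydrogens, and the geometry is set under equilibrating conditions. This returns to the route at 13 and bypasses 11 and 12.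

3. Step 11. E-selectivity at C10=C11 may erode, and the light-sensitive trienyl iodide may decompose in the presence of Lewis-acidic trivalent chromium. Fallback: setting out from 14, Colvin homologation with lithiated trimethylsilyldiazomethane (Me3SiCHN2, LiN(i-Pr)2, THF, −78 → 0 °C) gives the terminal alkyne tert-butyldimethyl{[(1S,4E)-3,5,5-trimethyl-4-[(2E)-3-methylpent-2-en-4-yn-1-ylidene]cyclohex-2-en-1-yl]oxy}silane F4. Syn-hydrozirconation with Cp2Zr(H)Cl (THF, 23 °C) and iodinolysis with I2 at 0 °C then give the (E)-alkenyl iodide with retention, returning to the route at 15.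

**Further compounds**

F1 | step 12 | (1E,3E,5E,7E)-1,8-diiodo-2,7-dimethylocta-1,3,5,7-tetraene | I/C=C(C)/C=C/C=C/C(C)=C/I
F2 | step 12 | tert-butyldimethyl{[(1S,4E)-3,5,5-trimethyl-4-[(2E,4E)-3-methyl-5-(tributylstannyl)penta-2,4-dien-1-ylidene]cyclohex-2-en-1-yl]oxy}silane | CC1=C[C@@H](O[Si](C)(C)C(C)(C)C)CC(C)(C)\C1=C/C=C(C)/C=C/[Sn](CCCC)(CCCC)CCCC
F3 | step 8 | (4S)-4-[(tert-butyldimethylsilyl)oxy]-1-[(Z)-2-ethoxyethenyl]-2,6,6-trimethylcyclohex-2-en-1-ol (mixture of C1 epimers) | CCO/C=C\C1(O)C(C)=C[C@@H](O[Si](C)(C)C(C)(C)C)CC1(C)C
F4 | step 11 | tert-butyldimethyl{[(1S,4E)-3,5,5-trimethyl-4-[(2E)-3-methylpent-2-en-4-yn-1-ylidene]cyclohex-2-en-1-yl]oxy}silane | CC1=C[C@@H](O[Si](C)(C)C(C)(C)C)CC(C)(C)\C1=C/C=C(C)/C#C
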